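**Retrosynthetic overview**
1. The oxirane is made last, by hydroxyl-directed asymmetric epoxidation of C4=C5 in the ten-membered 15-alcohol, as an oxidase would act on a germacrene.
2. The ten-membered ring is made by C6–C7 closure of a farnesyl-type chain (the 1,10-cyclisation of farnesyl diphosphate). A 3-substituted 2,5-dihydrofuran serves as the latent cis allyl cation plus 15-alkoxide, and a 2-(acetoxymethyl)allylsilane as the terminating olefin.
3. The chain comes from two olefin cross-metatheses (C1=C10 and C7=C11), one catalytic asymmetric allylboration (C9) and two esterifications.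
4. Building blocks: the dihydrofuran from 4-chlorobut-2-yn-1-ol and butenyl Grignard, the enal from 2-methylidenepropane-1,3-diol, and the acid from an Evans aldol.
5. Ring order: dihydrofuran (temporary), then the ten-membered carbocycle (the dihydrofuran opens in the same step), then the oxirane.

Assumption: germacrane numbering is used throughout (ring C1–C10, C11(=C13)–C12 on C7, C14 on C10, C15 on C4, acid carbons primed); the allylsilane precursor is used as its C7=C11 E/Z mixture because both isomers give the same product.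

**Step 1**
Reactants: 1 (4R)-4-benzyl-3-propanoyl-1,3-oxazolidin-2-one; 2 acetaldehyde
Product: 5 (4R)-4-benzyl-3-[(2R,3S)-3-hydroxy-2-methylbutanoyl]-1,3-oxazolidin-2-one, via Z-dibutylboron enolate 3 (not isolated), via dibutylboron aldolate 4 (not isolated)
Conditions: Bu2BOTf, i-Pr2NEt, CH2Cl2, 0 °C; MeCHO, −78 → 0 °C; then pH 7 buffer, MeOH, 30% H2O2, 0 °C
Reagents that add atoms: none
Why: Evans syn-aldol reaction; the Z boron enolate reacts through a closed Zimmerman–Traxler chair on the face away from the benzyl group, so the (R)-auxiliary sets C2' as R and C3' as S.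

**Step 2**
Reactants: 5 (4R)-4-benzyl-3-[(2R,3S)-3-hydroxy-2-methylbutanoyl]-1,3-oxazolidin-2-one
Product: 6 (4R)-4-benzyl-3-[(2R,3S)-2-methyl-3-(triethylsilyloxy)butanoyl]-1,3-oxazolidin-2-one
Conditions: Et3SiCl, imidazole, DMF, 0 °C → rt
Reagents that add atoms: chlorotriethylsilane, CC[Si](Cl)(CC)CC
Why: Imidazole-promoted silylation of the secondary alcohol; the ether keeps this hydroxyl out of the later acylation and of the silylium step and falls off in step 12.

**Step 3**
Reactants: 6 (4R)-4-benzyl-3-[(2R,3S)-2-methyl-3-(triethylsilyloxy)butanoyl]-1,3-oxazolidin-2-one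
Product: 8 (2R,3S)-2-methyl-3-(triethylsilyloxy)butanoic acid, via peroxy acid 7 (not isolated)
Conditions: LiOH, 30% H2O2, THF/H2O 3:1, 0 °C; then Na2SO3 aq; then 1 M HCl to pH 4, 0 °C
Reagents that add atoms: hydrogen peroxide (as LiOOH), OO
Why: Hydroperoxide cleavage of the N-acyl oxazolidinone attacks the exocyclic carbonyl selectively and does not epimerise C2'; sulfite reduces the peroxy acid.

**Step 4**
Reactants: 8 (2R,3S)-2-methyl-3-(triethylsilyloxy)butanoic acid; 9 2-methylidenepropane-1,3-diol
Product: 10 2-(hydroxymethyl)prop-2-en-1-yl (2R,3S)-2-methyl-3-(triethylsilyloxy)butanoate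
Conditions: DCC, DMAP (0.1 equiv), 9 (4 equiv), CH2Cl2, 0 °C → rt
Reagents that add atoms: none
Why: Steglich esterification; a fourfold excess of the symmetric diol makes the mono-ester the main product and the diol is washed out with water.

**Step 5**
Reactants: 10 2-(hydroxymethyl)prop-2-en-1-yl (2R,3S)-2-methyl-3-(triethylsilyloxy)butanoate
Product: 11 2-formylprop-2-en-1-yl (2R,3S)-2-methyl-3-(triethylsilyloxy)butanoate
Conditions: MnO2 (activated, 15 equiv), CH2Cl2, rt; filter, use at once
Reagents that add atoms: none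
Why: Selective allylic oxidation of the primary allylic alcohol by MnO2 gives the 2-substituted acrolein that carries C9, C10 and the complete C14 ester.

**Step 6**
Reactants: 12 4-chlorobut-2-yn-1-ol; 13 but-3-en-1-ylmagnesium bromide
Product: 16 2-(but-3-en-1-yl)buta-2,3-dien-1-ol, via bromomagnesium 4-chlorobut-2-yn-1-olate 14 (not isolated), via bromomagnesium allenyl alkoxide 15 (not isolated)
Conditions: 13 (2.3 equiv), CuI (10 mol%), THF, −78 → 0 °C; NH4Cl aq
Reagents that add atoms: none
Why: Copper-catalysed anti SN2' substitution of the propargylic chloride; the first equivalent of Grignard forms the magnesium alkoxide, which directs carbon delivery to the proximal alkyne carbon and gives the 2-substituted allenol.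

**Step 7**
Reactants: 16 2-(but-3-en-1-yl)buta-2,3-dien-1-ol
Product: 17 3-(but-3-en-1-yl)-2,5-dihydrofuran
Conditions: AuCl3 (2 mol%), CH2Cl2, rt
Reagents that add atoms: none
Why: Gold-catalysed 5-endo cycloisomerisation of the α-hydroxyallene; the ring formed locks C15 and C6 cis on the future C4=C5 bond, which is the ring-E geometry of the germacrene.

**Step 8**
Reactants: 17 3-(but-3-en-1-yl)-2,5-dihydrofuran; 11 2-formylprop-2-en-1-yl (2R,3S)-2-methyl-3-(triethylsilyloxy)butanoate
Product: 18 (2E)-5-(2,5-dihydrofuran-3-yl)-2-formylpent-2-en-1-yl (2R,3S)-2-methyl-3-(triethylsilyloxy)butanoate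
Conditions: second-generation Hoveyda–Grubbs catalyst, RuCl2(H2IMes)(=CH-C6H4-2-O-iPr) (5 mol%), 17 (3 equiv), CH2Cl2, 40 °C
Reagents that add atoms: none
Why: Olefin cross-metathesis of a terminal alkene with an α-substituted acrolein, which like methacrolein gives the E enal (formyl trans to the chain) and so sets the C1=C10 geometry; the trisubstituted ring alkene is inert.

**Step 9**
Reactants: 18 (2E)-5-(2,5-dihydrofuran-3-yl)-2-formylpent-2-en-1-yl (2R,3S)-2-methyl-3-(triethylsilyloxy)butanoate; 19 2-allyl-4,4,5,5-tetramethyl-1,3,2-dioxaborolane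
Product: 21 (2E)-5-(2,5-dihydrofuran-3-yl)-2-[(1R)-1-hydroxybut-3-en-1-yl]pent-2-en-1-yl (2R,3S)-2-methyl-3-(triethylsilyloxy)butanoate, via pinacol boronate ester 20 (not isolated)
Conditions: (R)-TRIP [(R)-3,3'-bis(2,4,6-triisopropylphenyl)-1,1'-binaphthyl-2,2'-diyl hydrogen phosphate] (5 mol%), 4 Å MS, toluene, −30 °C; aqueous work-up
Reagents that add atoms: none
Why: Chiral phosphoric acid-catalysed allylboration through a six-membered chair; the (R)-acid directs allyl transfer to the Re face of the aldehyde (the sense known for benzaldehyde and cinnamaldehyde), which sets C9 as R.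

**Step 10**
Reactants: 21 (2E)-5-(2,5-dihydrofuran-3-yl)-2-[(1R)-1-hydroxybut-3-en-1-yl]pent-2-en-1-yl (2R,3S)-2-methyl-3-(triethylsilyloxy)butanoate; 22 3-methylbut-2-enoic acid
Product: 23 C9 3-methylbut-2-enoate of 21
Conditions: DCC, DMAP (0.5 equiv), CH2Cl2, 0 °C → rt
Reagents that add atoms: none
Why: Steglich esterification of the secondary allylic alcohol; the carbodiimide method avoids the vinylketene path that deconjugates senecioyl chloride, and C9 is not touched.

**Step 11**
Reactants: 23 C9 3-methylbut-2-enoate of 21; 24 2-[(trimethylsilyl)methyl]prop-2-en-1-yl acetate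
Product: 25 acyclic precursor with the C7=C11(CH2OAc)(CH2SiMe3) allylsilane (E/Z mixture)
Conditions: second-generation Hoveyda–Grubbs catalyst, RuCl2(H2IMes)(=CH-C6H4-2-O-iPr) (10 mol%, two portions), 24 (5 equiv), CH2Cl2, 40 °C
Reagents that add atoms: none
Why: Olefin cross-metathesis of the only monosubstituted alkene with the 1,1-disubstituted allylsilane acetate; the trisubstituted and conjugated alkenes are inert and the C7=C11 geometry does not matter for the next step.

**Step 12**
Reactants: 25 acyclic precursor with the C7=C11(CH2OAc)(CH2SiMe3) allylsilane (E/Z mixture)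
Product: 27 ten-membered 15,3'-diol (1(10)E, ring-trans C4=C5, 7R, 9R), via macrocyclic 15-O-trimethylsilyl 3'-O-triethylsilyl ether 26 (not isolated)
Conditions: Me3SiNTf2 (10 mol%), 2,6-di-tert-butyl-4-methylpyridine (15 mol%), CH2Cl2, 1 mM by slow addition, −78 → −30 °C; then pyridine, HF·pyridine, THF, 0 °C → rt
Reagents that add atoms: none
Why: Proposed new method: the silylium catalyst binds the most basic oxygen (the ring ether) and the silyloxonium ionises at C6–O because this gives the prenyl-type allyl cation, while the ring has fixed C15 and C6 cis; C7 of the allylsilane traps the primary end C6 (ten-membered ring; closure onto C1=C10 is geometrically excluded for the E allyl unit), and loss of Me3Si+ from the β-silyl cation forms the C11=C13 methylidene and carries the chain, so the substrate isomerises with net silyl transfer from C13 to O15; C7 is set by 1,3-induction from the C9 ester in a chair-like closure with ester and forming isopropenyl unit both pseudo-equatorial (7,9-cis); the closest known reaction types are the Me3SiOTf-catalysed Hosomi–Sakurai allylation of acetals and allylic ethers and allylsilane-terminated cation–olefin cyclisation; HF·pyridine then removes both silyl groups.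

**Step 13**
Reactants: 27 ten-membered 15,3'-diol (1(10)E, ring-trans C4=C5, 7R, 9R)
Product: 28 CNP0227102.1
Conditions: Ti(OiPr)4 (0.5 equiv), L-(+)-diisopropyl tartrate (0.6 equiv), t-BuOOH (2 equiv, in decane), 4 Å MS, CH2Cl2, −20 °C; aqueous tartaric acid work-up
Reagents that add atoms: tert-butyl hydroperoxide, CC(C)(C)OO
Why: Katsuki–Sharpless asymmetric epoxidation; only the free allylic alcohol binds titanium, so only C4=C5 reacts, and L-(+)-tartrate (the series that gives (2S)-glycidols) delivers oxygen to the face that makes C4 S and C5 R, the trans oxirane following from the ring-E alkene.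

**Compound list**
1 | (4R)-4-benzyl-3-propanoyl-1,3-oxazolidin-2-one | CCC(=O)N1C(=O)OC[C@H]1Cc1ccccc1 | starting material
2 | acetaldehyde | CC=O | starting material
3 | Z-dibutylboron enolate of 1 | C/C=C(\OB(CCCC)CCCC)N1C(=O)OC[C@H]1Cc1ccccc1 | intermediate
4 | dibutylboron aldolate (O-BBu2 derivative of 5) | O=C([C@H](C)[C@H](C)OB(CCCC)CCCC)N1C(=O)OC[C@H]1Cc1ccccc1 | intermediate
5 | (4R)-4-benzyl-3-[(2R,3S)-3-hydroxy-2-methylbutanoyl]-1,3-oxazolidin-2-one | O=C([C@H](C)[C@H](C)O)N1C(=O)OC[C@H]1Cc1ccccc1 | intermediate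
6 | (4R)-4-benzyl-3-[(2R,3S)-2-methyl-3-(triethylsilyloxy)butanoyl]-1,3-oxazolidin-2-one | O=C([C@H](C)[C@H](C)O[Si](CC)(CC)CC)N1C(=O)OC[C@H]1Cc1ccccc1 | intermediate
7 | (2R,3S)-2-methyl-3-(triethylsilyloxy)butaneperoxoic acid | OOC(=O)[C@H](C)[C@H](C)O[Si](CC)(CC)CC | intermediate
8 | (2R,3S)-2-methyl-3-(triethylsilyloxy)butanoic acid | OC(=O)[C@H](C)[C@H](C)O[Si](CC)(CC)CC | intermediate
9 | 2-methylidenepropane-1,3-diol | C=C(CO)CO | starting material
10 | 2-(hydroxymethyl)prop-2-en-1-yl (2R,3S)-2-methyl-3-(triethylsilyloxy)butanoate | C=C(CO)COC(=O)[C@H](C)[C@H](C)O[Si](CC)(CC)CC | intermediate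
11 | 2-formylprop-2-en-1-yl (2R,3S)-2-methyl-3-(triethylsilyloxy)butanoate | C=C(C=O)COC(=O)[C@H](C)[C@H](C)O[Si](CC)(CC)CC | intermediate
12 | 4-chlorobut-2-yn-1-ol | OCC#CCCl | starting material
13 | but-3-en-1-ylmagnesium bromide | C=CCC[Mg]Br | starting material
14 | bromomagnesium 4-chlorobut-2-yn-1-olate | ClCC#CCO[Mg]Br | intermediate
15 | bromomagnesium 2-(but-3-en-1-yl)buta-2,3-dien-1-olate | C=CCCC(=C=C)CO[Mg]Br | intermediate
16 | 2-(but-3-en-1-yl)buta-2,3-dien-1-ol | C=CCCC(=C=C)CO | intermediate
17 | 3-(but-3-en-1-yl)-2,5-dihydrofuran | C=CCCC1=CCOC1 | intermediate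
18 | (2E)-5-(2,5-dihydrofuran-3-yl)-2-formylpent-2-en-1-yl (2R,3S)-2-methyl-3-(triethylsilyloxy)butanoate (C9 aldehyde, C1=C10 E) | O=C/C(COC(=O)[C@H](C)[C@H](C)O[Si](CC)(CC)CC)=C/CCC1=CCOC1 | intermediate
19 | 2-allyl-4,4,5,5-tetramethyl-1,3,2-dioxaborolane | C=CCB1OC(C)(C)C(C)(C)O1 | starting material
20 | pinacol boronate ester of 21 | C=CC[C@@H](OB1OC(C)(C)C(C)(C)O1)/C(COC(=O)[C@H](C)[C@H](C)O[Si](CC)(CC)CC)=C/CCC1=CCOC1 | intermediate
21 | (2E)-5-(2,5-dihydrofuran-3-yl)-2-[(1R)-1-hydroxybut-3-en-1-yl]pent-2-en-1-yl (2R,3S)-2-methyl-3-(triethylsilyloxy)butanoate (9R alcohol) | C=CC[C@@H](O)/C(COC(=O)[C@H](C)[C@H](C)O[Si](CC)(CC)CC)=C/CCC1=CCOC1 | intermediate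
22 | 3-methylbut-2-enoic acid | CC(C)=CC(=O)O | starting material
23 | C9 3-methylbut-2-enoate of 21 (9R) | C=CC[C@@H](OC(=O)C=C(C)C)/C(COC(=O)[C@H](C)[C@H](C)O[Si](CC)(CC)CC)=C/CCC1=CCOC1 | intermediate
24 | 2-[(trimethylsilyl)methyl]prop-2-en-1-yl acetate | CC(=O)OCC(=C)C[Si](C)(C)C | starting material
25 | acyclic precursor: 23 with the terminal vinyl replaced by CH=C(CH2OAc)CH2SiMe3 (C7=C11 E/Z mixture; dihydrofuran oxygen bridges C15 and C6; 9R) | CC(=O)OCC(C[Si](C)(C)C)=CC[C@@H](OC(=O)C=C(C)C)/C(COC(=O)[C@H](C)[C@H](C)O[Si](CC)(CC)CC)=C/CCC1=CCOC1 | intermediate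
26 | 12-acetoxy-9-(3-methylbut-2-enoyloxy)-15-(trimethylsilyloxy)germacra-1(10)E,4,11(13)-trien-14-yl (2R,3S)-2-methyl-3-(triethylsilyloxy)butanoate (ring-trans C4=C5, 7R, 9R) | C=C(COC(C)=O)[C@H]1C[C@@H](OC(=O)C=C(C)C)/C(COC(=O)[C@H](C)[C@H](C)O[Si](CC)(CC)CC)=C/CC/C(CO[Si](C)(C)C)=C/C1 | intermediate
27 | 12-acetoxy-15-hydroxy-9-(3-methylbut-2-enoyloxy)germacra-1(10)E,4,11(13)-trien-14-yl (2R,3S)-3-hydroxy-2-methylbutanoate (ring-trans C4=C5, 4Z by CIP; 7R, 9R, same spatial arrangement at C7 as 7S in 28) | C=C(COC(C)=O)[C@H]1C[C@@H](OC(=O)C=C(C)C)/C(COC(=O)[C@H](C)[C@H](C)O)=C/CC/C(CO)=C/C1 | intermediate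
28 | CNP0227102.1: (4S,5R,7S,9R)-12-acetoxy-4,5-epoxy-15-hydroxy-9-(3-methylbut-2-enoyloxy)germacra-1(10)E,11(13)-dien-14-yl (2R,3S)-3-hydroxy-2-methylbutanoate | C=C(COC(C)=O)[C@H]1C[C@@H](OC(=O)C=C(C)C)/C(COC(=O)[C@H](C)[C@H](C)O)=C/CC[C@@]2(CO)O[C@@H]2C1 | target

**Step count and risks**
Total steps: 13. Longest linear sequence: 11 (steps 1–5 and 8–13).

Most likely to fail:

1. Step 12 (silylium-catalysed macrocyclisation). The risks are ionisation of the C9 allylic ester instead of the ring ether, E1 loss from the allyl cation, rotation of the cation before closure (4Z ring isomer), and the C7 epimer. The fallback sets out from 25 and comes back at 27, and replaces the catalytic ether ionisation by a stoichiometric halide abstraction that the carboxylic esters cannot answer. Trichloroacetyl chloride and NaI (MeCN, −20 °C) cleave the dihydrofuran at C6 to the ring-opened allylic iodide 15-trichloroacetate F1. AgOTf with 2,6-di-tert-butyl-4-methylpyridine (CH2Cl2, 1 mM, −40 °C) removes iodide, and the allylsilane closes the ring to the macrocyclic 15-trichloroacetate F2, whose ester oxygen cannot re-close onto C6. NH3 in MeOH (0 °C, trichloroacetate only) and then HF·pyridine give 27.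

2. Step 11 (cross-metathesis with a bulky 1,1-disubstituted allylsilane). The risk is low conversion and homodimer of 23. The fallback sets out from 23 and comes back at 25, and uses an α-substituted acrolein, the partner class already used in step 8. 2-[(Trimethylsilyl)methyl]prop-2-enal F3 (MnO2 oxidation of commercial 2-[(trimethylsilyl)methyl]prop-2-en-1-ol) is cross-metathesised with 23 under the step 8 conditions to the C12 enal F4 (formyl trans to C8). NaBH4/CeCl3 (MeOH, −78 °C) reduces only the aldehyde to the C12 allylic alcohol F5, and Ac2O/pyridine gives 25 as a single C7=C11 isomer.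

3. Step 13 (epoxidation). The risks are a slow reaction (the ring carbon C6 is cis to CH2OH) and a mismatch between the tartrate and the ring conformer that presents the required face. The fallback sets out from 27 and comes back at 28, and replaces the hydroxyl-directed titanium peroxide by a chiral dioxirane that is not directed by the hydroxyl. Shi epoxidation with the D-fructose-derived ketone and KHSO5 (as Oxone) in buffered MeCN/dimethoxymethane at 0 °C attacks the most electron-rich alkene, C4=C5. By the spiro transition-state model it delivers oxygen to the face that gives (R,R)-epoxides from trans olefins, which is the face needed here. It makes no new compound (none F0).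

**Further compounds**
F1 | step 12 | ring-opened 25: C6 allylic iodide, 15-O-trichloroacetate (C15 and C6 cis on C4=C5) | CC(=O)OCC(C[Si](C)(C)C)=CC[C@@H](OC(=O)C=C(C)C)/C(COC(=O)[C@H](C)[C@H](C)O[Si](CC)(CC)CC)=C/CC/C(COC(=O)C(Cl)(Cl)Cl)=C/CI
F2 | step 12 | macrocycle 26 with 15-O-trichloroacetyl in place of 15-O-trimethylsilyl | C=C(COC(C)=O)[C@H]1C[C@@H](OC(=O)C=C(C)C)/C(COC(=O)[C@H](C)[C@H](C)O[Si](CC)(CC)CC)=C/CC/C(COC(=O)C(Cl)(Cl)Cl)=C/C1
F3 | step 11 | 2-[(trimethylsilyl)methyl]prop-2-enal | C=C(C=O)C[Si](C)(C)C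
F4 | step 11 | C12 aldehyde analogue of 25 (CHO in place of CH2OAc, formyl trans to C8) | O=C/C(C[Si](C)(C)C)=C/C[C@@H](OC(=O)C=C(C)C)/C(COC(=O)[C@H](C)[C@H](C)O[Si](CC)(CC)CC)=C/CCC1=CCOC1
F5 | step 11 | C12 alcohol analogue of 25 (CH2OH in place of CH2OAc) | OC/C(C[Si](C)(C)C)=C/C[C@@H](OC(=O)C=C(C)C)/C(COC(=O)[C@H](C)[C@H](C)O[Si](CC)(CC)CC)=C/CCC1=CCOC1
F0 | step 13 | none | none
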